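(All runs come from a simulation with made-up constants; the scatter is artificial.)

The product in elm slowed long before the starting material was gone, and I had to say what it stood at after 3.0 d and which late move would pay.

all flasks: starting material 0.80 M

| charge | reagent | free catalyst | remark | time |
|---|---|---|---|---|
| elm | 0.90 equiv | 1 mol% | the very flask that is asked about, followed so far |  |
| cedar | 0.90 equiv | 1.5 mol% | run made earlier |  |
| flask | 0.900 equiv | 1 mol% |  | 3.0 d |

| run | time / h | product / % | starting material / % |
|---|---|---|---|
| elm | 5.00 | 43.9 | 56.4 |
| elm | 15.0 | 58.9 | 41.5 |
| elm | 25.0 | 64.8 | 34.2 |
| elm | 40.0 | 71.8 | 28.4 |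
| elm | 60.0 | 75.4 | 25.9 |
| cedar | 0.833 | 28.1 | 72.4 |
| cedar | 1.50 | 34.4 | 65.3 |
| cedar | 2.50 | 40.0 | 60.5 |
| cedar | 3.00 | 42.1 | 57.3 |
| cedar | 4.00 | 45.5 | 56.1 |

(standard deviation of a reading: 1 percentage point)

- south: change nothing and wait 40 h more
- north-west: at 3.0 d add free catalyst, 100% of the amount charged, then wait 40 h
- east: at 3.0 d add reagent, 100% of the amount charged, then wait 40 h
- west: at 3.0 d take out 90% of the product then present, then wait 40 h

- removed product is counted in
- what may be going on: catalyst intermediate B -> catalyst intermediate C; catalyst intermediate C -> free catalyst + product; reagent + free catalyst -> catalyst intermediate A; starting material + catalyst intermediate A <-> catalyst intermediate B; free catalyst <-> dormant form; 2 catalyst intermediate A -> spent catalyst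
- additions bring no volume worth counting

- product, in percent of the starting material first charged, at 3.0 d
- which option adds most product ("none" when 2 percentage points or less is all one gets) (south / north-west / east / west / none)
- product present, with what was taken out counted in, in percent of the starting material first charged, after east
- product present, with what was taken out counted in, in percent of the starting material first charged, after west

Elm made 43.9% in its first 5.00 h but 3.6 percentage points in its last 20.0 h. At the last reading, 24.6% of the charge was still not product. So I took two extremes. If the catalyst in elm stopped at the last reading, the product stayed at 75.4%. If the last rate held unfaded, it reached 77.6%. The rate had fallen from each interval to the next, so I put elm between them.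

To place it, I supposed that the rate followed the starting material and that the working catalyst fell as one over time. The unconverted share then falls as a power of loading times time. Elm's first and last readings give that power as 0.332, and I called it the fade exponent: the logarithm of the drop in unconverted share over the logarithm of the growth in loading times time. Cedar at 3.00 h had the clock of elm at 4.50 h. It read 42.1%, and the exponent gives 41.9%. For elm at 3.0 d it leaves 23.2% unconverted, so my product was 76.8%, below the upper extreme.

The forecast said 77.5%, a little above mine. It chose north-west, with 81.5% after east and 80.5% after west, holding that “the catalyst is the limit, not reagent”.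

Elm gave 77.2%. North-west added 11 points, the most, against 5.8 points for east and 3.7 points for south. East ended at 83.1% and west at 81.0%.

    catalyst intermediate B → catalyst intermediate C (k = 2.60 s⁻¹)
    catalyst intermediate C → free catalyst + product (k = 0.190 s⁻¹)
    reagent + free catalyst → catalyst intermediate A (k = 0.0650 M⁻¹ s⁻¹)
    starting material + catalyst intermediate A ⇌ catalyst intermediate B (K = 14.0 M⁻¹, k = 0.0440 M⁻¹ s⁻¹)
    free catalyst ⇌ dormant form (K = 2.00, k = 1.50 × 10⁻⁴ s⁻¹)
    2 catalyst intermediate A → spent catalyst (k = 0.200 M⁻¹ s⁻¹)

The path taking catalyst intermediate A in pairs to spent catalyst, together with reading at 3.0 d and not ten times later, held elm at 77.2%: without the path it gave 90.0%, and the later reading gave 88.9%. The same path acted on north-west too: the gain there was 11 points with the path and 0 points without it. From elm's value, the fade exponent gives 3.1 points for waiting, where south added 3.7 points. For a neighbour of elm with 4 mol% of free catalyst, the exponent gave 85.6%, and that neighbour stood at 84.4%.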